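**Retrosynthetic overview**
1. Target 20 ⇒ reagent-controlled syn-aldol of pentan-3-one (1) with epoxy-enal 18; 18 ⇒ site- and face-selective epoxidation of dienal 17.
2. 17 ⇒ Pd/formate hydrogenolysis of the tertiary allylic carbonate 15 (sets the ring C–H, side chain cis to the pyranone); 15 ⇒ dienone 10 + a 2-lithioallyl silyl ether.
3. 10 ⇒ α-methylation and dehydrogenation of cyclohexenone 8.
4. 8 ⇒ key step: enantioselective one-carbon ring expansion of 3-methylcyclopent-2-enone (7) by the pyranyl diazoethane 6 (1,2-alkenyl shift with loss of N2), which builds the carbocycle and the quaternary centre.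
5. Ring order: pyranone first (from 1 + methylmalonyl dichloride), then cyclopentenone → cyclohexenone, epoxide last.

Assumption: the target is (4R,5R) in the side chain and (1S,2R,3R,6R) in the epoxycyclohexene as drawn; compounds 1, 2, 7 and 11 are bought; "(+)-Ipc2BOTf" is the reagent from (−)-α-pinene.

**Step 1**
Reactants: 1 pentan-3-one; 2 2-methylpropanedioyl dichloride
Product: 4 6-ethyl-4-hydroxy-3,5-dimethyl-2H-pyran-2-one, via silyl enol ether 3 (not isolated)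
Conditions: TMSOTf, Et3N, Et2O, 0 °C; decant ether layer; then 2, Et2O, −20 °C → rt
Reagents that add atoms: none
Why: Effenberger-type pyranone synthesis, in which the silyl enol ether is C-acylated by one acid chloride and the enol oxygen closes onto the second (no stereocentre).

**Step 2**
Reactants: 4 6-ethyl-4-hydroxy-3,5-dimethyl-2H-pyran-2-one
Product: 5 6-ethyl-2-methoxy-3,5-dimethyl-4H-pyran-4-one
Conditions: MeOTf, CH2Cl2, rt; aq NaHCO3
Reagents that add atoms: methyl triflate COS(=O)(=O)C(F)(F)F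
Why: Hard O-alkylation at the lactone carbonyl oxygen followed by proton loss gives the α-methoxy-γ-pyranone (Beak-type selective methylation).

**Step 3**
Reactants: 5 6-ethyl-2-methoxy-3,5-dimethyl-4H-pyran-4-one
Product: 6 2-(1-diazoethyl)-6-methoxy-3,5-dimethyl-4H-pyran-4-one
Conditions: LiHMDS, THF, −78 °C; 4-nitrobenzenesulfonyl azide, −78 → 0 °C; aq NH4Cl; used cold and at once
Reagents that add atoms: 4-nitrobenzenesulfonyl azide [N-]=[N+]=NS(=O)(=O)c1ccc(cc1)[N+](=O)[O-]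
Why: Regitz-type diazo transfer to the vinylogous lithium enolate formed at the ethyl CH2, the only acidic site of 5.

**Step 4**
Reactants: 6 2-(1-diazoethyl)-6-methoxy-3,5-dimethyl-4H-pyran-4-one; 7 3-methylcyclopent-2-en-1-one
Product: 8 (2S)-2-(6-methoxy-3,5-dimethyl-4-oxo-4H-pyran-2-yl)-2,4-dimethylcyclohex-3-en-1-one
Conditions: Sc(OTf)3 (10 mol%), homochiral iPr-tris(oxazoline) ligand (12 mol%; enantiomer chosen for the required 2S configuration), slow addition of 6, toluene/CH2Cl2, −45 °C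
Reagents that add atoms: none
Why: Proposed new method: the chiral Sc(III) Lewis acid binds the enone C=O, the diazo carbon adds 1,2 through one prochiral face, and the alkenyl carbon C2 anti-periplanar to the leaving N2 undergoes a 1,2-shift with inversion at the diazo carbon, which gives the β,γ-enone and the (S) quaternary centre in one event; the closest known reaction type is the Sc(III)-catalysed enantioselective diazoalkane–ketone homologation (Tiffeneau–Demjanov-type ring expansion) of simple cycloalkanones, not yet shown for an enone with alkenyl migration or for a heteroaryl-stabilised disubstituted diazoalkane.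

**Step 5**
Reactants: 8 (2S)-2-(6-methoxy-3,5-dimethyl-4-oxo-4H-pyran-2-yl)-2,4-dimethylcyclohex-3-en-1-one
Product: 9 (2S,6RS)-2-(6-methoxy-3,5-dimethyl-4-oxo-4H-pyran-2-yl)-2,4,6-trimethylcyclohex-3-en-1-one
Conditions: LDA, THF, −78 °C; MeI, −78 → −20 °C
Reagents that add atoms: iodomethane CI
Why: Kinetic enolate alkylation; only C6 can enolise because C2 is quaternary, and the new C6 centre is of no consequence since it becomes sp2 in step 6.

**Step 6**
Reactants: 9 (2S,6RS)-2-(6-methoxy-3,5-dimethyl-4-oxo-4H-pyran-2-yl)-2,4,6-trimethylcyclohex-3-en-1-one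
Product: 10 (6S)-6-(6-methoxy-3,5-dimethyl-4-oxo-4H-pyran-2-yl)-2,4,6-trimethylcyclohexa-2,4-dien-1-one
Conditions: IBX, DMSO/PhF, 65 °C
Reagents that add atoms: none
Why: IBX (Nicolaou) α,β-dehydrogenation can only occur at C6–C5 and gives the conjugated 2,4-dienone, which cannot aromatise because C6 is quaternary.

**Step 7**
Reactants: 11 2-bromoprop-2-en-1-ol
Product: 12 [(2-bromoprop-2-en-1-yl)oxy]triethylsilane
Conditions: TESCl, imidazole, CH2Cl2, 0 °C
Reagents that add atoms: chlorotriethylsilane CC[Si](Cl)(CC)CC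
Why: Standard silylation of a primary alcohol (protecting-group step).

**Step 8**
Reactants: 12 [(2-bromoprop-2-en-1-yl)oxy]triethylsilane; 10 (6S)-6-(6-methoxy-3,5-dimethyl-4-oxo-4H-pyran-2-yl)-2,4,6-trimethylcyclohexa-2,4-dien-1-one
Product: 15 methyl (1R,6S)-6-(6-methoxy-3,5-dimethyl-4-oxo-4H-pyran-2-yl)-2,4,6-trimethyl-1-{3-[(triethylsilyl)oxy]prop-1-en-2-yl}cyclohexa-2,4-dien-1-yl carbonate, via vinyllithium 13 (not isolated), via lithium alkoxide 14 (not isolated)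
Conditions: 12, t-BuLi (2 equiv), Et2O, −78 °C; 10, LaCl3·2LiCl (30 mol%), THF, −78 °C; ClCO2Me, −78 → 0 °C; used crude
Reagents that add atoms: methyl chloroformate COC(=O)Cl
Why: Br–Li exchange, then La-assisted 1,2-addition to the non-enolisable dienone C=O from the face anti to the pyranone, and O-acylation of the alkoxide in situ; the carbinol configuration is not critical because it is erased in step 9.

**Step 9**
Reactants: 15 methyl (1R,6S)-6-(6-methoxy-3,5-dimethyl-4-oxo-4H-pyran-2-yl)-2,4,6-trimethyl-1-{3-[(triethylsilyl)oxy]prop-1-en-2-yl}cyclohexa-2,4-dien-1-yl carbonate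
Product: 16 triethyl({2-[(1R,6R)-6-(6-methoxy-3,5-dimethyl-4-oxo-4H-pyran-2-yl)-2,4,6-trimethylcyclohexa-2,4-dien-1-yl]prop-2-en-1-yl}oxy)silane
Conditions: Pd2(dba)3·CHCl3 (2.5 mol%), n-Bu3P (10 mol%), HCO2H, Et3N, THF, 25 °C
Reagents that add atoms: none
Why: Tsuji–Mandai formate hydrogenolysis, in which Pd sits on the π-allyl face anti to the pyranone and the hydride from formate goes from the Pd face to the most substituted (ring) terminus, so the exo-methylene is kept and the new C1–H is cis to the C6 methyl, i.e. the side chain is cis to the pyranone.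

**Step 10**
Reactants: 16 triethyl({2-[(1R,6R)-6-(6-methoxy-3,5-dimethyl-4-oxo-4H-pyran-2-yl)-2,4,6-trimethylcyclohexa-2,4-dien-1-yl]prop-2-en-1-yl}oxy)silane
Product: 17 2-[(1S,6R)-6-(6-methoxy-3,5-dimethyl-4-oxo-4H-pyran-2-yl)-2,4,6-trimethylcyclohexa-2,4-dien-1-yl]prop-2-enal
Conditions: (COCl)2, DMSO, CH2Cl2, −78 → −40 °C; Et3N, −78 °C; cold quench
Reagents that add atoms: none
Why: Swern conditions cleave and oxidise a primary allylic TES ether directly to the enal, and the cold quench avoids γ-deprotonation at the ring C1–H.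

**Step 11**
Reactants: 17 2-[(1S,6R)-6-(6-methoxy-3,5-dimethyl-4-oxo-4H-pyran-2-yl)-2,4,6-trimethylcyclohexa-2,4-dien-1-yl]prop-2-enal
Product: 18 2-[(1S,2S,3R,6R)-3-(6-methoxy-3,5-dimethyl-4-oxo-4H-pyran-2-yl)-1,3,5-trimethyl-7-oxabicyclo[4.1.0]hept-4-en-2-yl]prop-2-enal
Conditions: DMDO (1.05 equiv), acetone, −40 → −20 °C
Reagents that add atoms: dimethyldioxirane CC1(C)OO1
Why: Electrophilic dioxirane epoxidation takes the ring C2=C3 bond (C4=C5 is shielded on both faces by the quaternary C6, the enal C=C is electron-poor) from the face anti to the adjacent side chain, which sets both epoxide carbons.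

**Step 12**
Reactants: 18 2-[(1S,2S,3R,6R)-3-(6-methoxy-3,5-dimethyl-4-oxo-4H-pyran-2-yl)-1,3,5-trimethyl-7-oxabicyclo[4.1.0]hept-4-en-2-yl]prop-2-enal; 1 pentan-3-one
Product: 20 (4R,5R)-5-hydroxy-6-[(1S,2R,3R,6R)-3-(6-methoxy-3,5-dimethyl-4-oxo-4H-pyran-2-yl)-1,3,5-trimethyl-7-oxabicyclo[4.1.0]hept-4-en-2-yl]-4-methylhept-6-en-3-one, via boron enolate 19 (not isolated)
Conditions: 1, (+)-Ipc2BOTf, i-Pr2NEt, CH2Cl2, −78 °C; 18, −78 → −20 °C; H2O2, MeOH, pH 7 buffer, 0 °C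
Reagents that add atoms: none
Why: Paterson boron aldol, in which the (Z)-enol diisopinocampheylborinate reacts through a Zimmerman–Traxler chair to give the syn adduct and the (+)-Ipc ligands are chosen for attack on the aldehyde Re face, giving (4R,5R).

**Compound list**
1 | pentan-3-one | CCC(=O)CC | starting material
2 | 2-methylpropanedioyl dichloride (methylmalonyl dichloride) | CC(C(=O)Cl)C(=O)Cl | starting material
3 | (Z)-3-(trimethylsilyloxy)pent-2-ene | C/C=C(/CC)O[Si](C)(C)C | intermediate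
4 | 6-ethyl-4-hydroxy-3,5-dimethyl-2H-pyran-2-one | CCC1=C(C)C(O)=C(C)C(=O)O1 | intermediate
5 | 6-ethyl-2-methoxy-3,5-dimethyl-4H-pyran-4-one | CCc1oc(OC)c(C)c(=O)c1C | intermediate
6 | 2-(1-diazoethyl)-6-methoxy-3,5-dimethyl-4H-pyran-4-one | CC(=[N+]=[N-])c1oc(OC)c(C)c(=O)c1C | intermediate
7 | 3-methylcyclopent-2-en-1-one | CC1=CC(=O)CC1 | starting material
8 | (2S)-2-(6-methoxy-3,5-dimethyl-4-oxo-4H-pyran-2-yl)-2,4-dimethylcyclohex-3-en-1-one | CC1=C[C@@](C)(c2oc(OC)c(C)c(=O)c2C)C(=O)CC1 | intermediate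
9 | (2S,6RS)-2-(6-methoxy-3,5-dimethyl-4-oxo-4H-pyran-2-yl)-2,4,6-trimethylcyclohex-3-en-1-one | CC1=C[C@@](C)(c2oc(OC)c(C)c(=O)c2C)C(=O)C(C)C1 | intermediate
10 | (6S)-6-(6-methoxy-3,5-dimethyl-4-oxo-4H-pyran-2-yl)-2,4,6-trimethylcyclohexa-2,4-dien-1-one | CC1=C[C@@](C)(c2oc(OC)c(C)c(=O)c2C)C(=O)C(C)=C1 | intermediate
11 | 2-bromoprop-2-en-1-ol | C=C(Br)CO | starting material
12 | [(2-bromoprop-2-en-1-yl)oxy]triethylsilane | C=C(Br)CO[Si](CC)(CC)CC | intermediate
13 | {3-[(triethylsilyl)oxy]prop-1-en-2-yl}lithium | [Li]C(=C)CO[Si](CC)(CC)CC | intermediate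
14 | lithium (1R,6R)-6-(6-methoxy-3,5-dimethyl-4-oxo-4H-pyran-2-yl)-2,4,6-trimethyl-1-{3-[(triethylsilyl)oxy]prop-1-en-2-yl}cyclohexa-2,4-dien-1-olate (same spatial arrangement as 15) | C=C(CO[Si](CC)(CC)CC)[C@]1(O[Li])C(C)=CC(C)=C[C@@]1(C)c1oc(OC)c(C)c(=O)c1C | intermediate
15 | methyl (1R,6S)-6-(6-methoxy-3,5-dimethyl-4-oxo-4H-pyran-2-yl)-2,4,6-trimethyl-1-{3-[(triethylsilyl)oxy]prop-1-en-2-yl}cyclohexa-2,4-dien-1-yl carbonate | C=C(CO[Si](CC)(CC)CC)[C@]1(OC(=O)OC)C(C)=CC(C)=C[C@@]1(C)c1oc(OC)c(C)c(=O)c1C | intermediate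
16 | triethyl({2-[(1R,6R)-6-(6-methoxy-3,5-dimethyl-4-oxo-4H-pyran-2-yl)-2,4,6-trimethylcyclohexa-2,4-dien-1-yl]prop-2-en-1-yl}oxy)silane | C=C(CO[Si](CC)(CC)CC)[C@H]1C(C)=CC(C)=C[C@@]1(C)c1oc(OC)c(C)c(=O)c1C | intermediate
17 | 2-[(1S,6R)-6-(6-methoxy-3,5-dimethyl-4-oxo-4H-pyran-2-yl)-2,4,6-trimethylcyclohexa-2,4-dien-1-yl]prop-2-enal | C=C(C=O)[C@H]1C(C)=CC(C)=C[C@@]1(C)c1oc(OC)c(C)c(=O)c1C | intermediate
18 | 2-[(1S,2S,3R,6R)-3-(6-methoxy-3,5-dimethyl-4-oxo-4H-pyran-2-yl)-1,3,5-trimethyl-7-oxabicyclo[4.1.0]hept-4-en-2-yl]prop-2-enal | C=C(C=O)[C@H]1[C@]2(C)O[C@@H]2C(C)=C[C@@]1(C)c1oc(OC)c(C)c(=O)c1C | intermediate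
19 | (Z)-pent-2-en-3-yl di[(+)-isopinocampheyl]borinate | C/C=C(/CC)OB([C@H]1C[C@H]2C[C@@H]([C@@H]1C)C2(C)C)[C@H]1C[C@H]2C[C@@H]([C@@H]1C)C2(C)C | intermediate
20 | (4R,5R)-5-hydroxy-6-[(1S,2R,3R,6R)-3-(6-methoxy-3,5-dimethyl-4-oxo-4H-pyran-2-yl)-1,3,5-trimethyl-7-oxabicyclo[4.1.0]hept-4-en-2-yl]-4-methylhept-6-en-3-one | C=C([C@H](O)[C@@H](C)C(=O)CC)[C@H]1[C@]2(C)O[C@@H]2C(C)=C[C@@]1(C)c1oc(OC)c(C)c(=O)c1C | target

**Count**
Total: 12 steps. Longest linear sequence: 11 steps (1 → 2 → 3 → 4 → 5 → 6 → 8 → 9 → 10 → 11 → 12); step 7 is the side branch.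

**Three steps most likely to fail**

Step 4 (the new ring expansion). Risks are migration of the ring CH2 instead of the alkenyl carbon, loss of 6 by 1,2-H shift to the vinylpyranone, and low ee. Fallback with known chemistry, setting out from 5 and returning at 8: lithiate 5 (LiHMDS, THF, −78 °C) and quench with MeSeSeMe to give 2-methoxy-3,5-dimethyl-6-[1-(methylselanyl)ethyl]-4H-pyran-4-one F1. Deprotonate F1 with LDA and add it 1,2 to 7 to give the β-hydroxy selenide 1-[1-(6-methoxy-3,5-dimethyl-4-oxo-4H-pyran-2-yl)-1-(methylselanyl)ethyl]-3-methylcyclopent-2-en-1-ol F2 (diastereomer mixture). Se-methylation (MeOTf, CH2Cl2, −40 °C → rt) triggers the Krief-type selenonium semipinacol ring expansion, for which alkenyl migration is the established course, and gives racemic 2-(6-methoxy-3,5-dimethyl-4-oxo-4H-pyran-2-yl)-2,4-dimethylcyclohex-3-en-1-one F3. Preparative chiral SFC of F3 gives 8.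

Step 9 (hydrogenolysis). Risks are hydride delivery to another terminus of the extended π-allyl system, or elimination to a tetraene. Fallback setting out from 9 and returning at 17, using deconjugative protonation to set the ring C–H:
- KHMDS/PhNTf2 converts 9 into the enol triflate (6S)-6-(6-methoxy-3,5-dimethyl-4-oxo-4H-pyran-2-yl)-2,4,6-trimethylcyclohexa-1,4-dien-1-yl trifluoromethanesulfonate F4.
- Carbonylative Stille coupling (Pd(PPh3)4, CO, Me4Sn, LiCl) gives the methyl ketone 1-[(6R)-6-(6-methoxy-3,5-dimethyl-4-oxo-4H-pyran-2-yl)-2,4,6-trimethylcyclohexa-1,4-dien-1-yl]ethan-1-one F5.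
- Extended enolate formation (KOt-Bu, THF/t-BuOH) and kinetic AcOH quench protonates anti to the pyranone and gives 1-[(1S,6R)-6-(6-methoxy-3,5-dimethyl-4-oxo-4H-pyran-2-yl)-2,4,6-trimethylcyclohexa-2,4-dien-1-yl]ethan-1-one F6.
- LDA/PhNTf2 at the methyl group gives 1-[(1S,6R)-6-(6-methoxy-3,5-dimethyl-4-oxo-4H-pyran-2-yl)-2,4,6-trimethylcyclohexa-2,4-dien-1-yl]ethenyl trifluoromethanesulfonate F7.
- Pd-catalysed reductive carbonylation of F7 (CO, Bu3SnH) gives 17.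

Step 11 (epoxidation). Risks are attack at the other ring alkene or the wrong face, and oxidation of the aldehyde. Fallback setting out from 16 and returning at 18, using catalyst control before the aldehyde exists: Shi epoxidation of 16 (fructose-derived ketone in the enantiomeric series matched to delivery anti to the side chain, Oxone, pH 10.5) gives triethyl({2-[(1S,2R,3R,6R)-3-(6-methoxy-3,5-dimethyl-4-oxo-4H-pyran-2-yl)-1,3,5-trimethyl-7-oxabicyclo[4.1.0]hept-4-en-2-yl]prop-2-en-1-yl}oxy)silane F8. TBAF gives 2-[(1S,2R,3R,6R)-3-(6-methoxy-3,5-dimethyl-4-oxo-4H-pyran-2-yl)-1,3,5-trimethyl-7-oxabicyclo[4.1.0]hept-4-en-2-yl]prop-2-en-1-ol F9. Buffered Dess–Martin oxidation of F9 gives 18.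

**Further compounds**
F1 | step 4 | 2-methoxy-3,5-dimethyl-6-[1-(methylselanyl)ethyl]-4H-pyran-4-one | CC([Se]C)c1oc(OC)c(C)c(=O)c1C
F2 | step 4 | 1-[1-(6-methoxy-3,5-dimethyl-4-oxo-4H-pyran-2-yl)-1-(methylselanyl)ethyl]-3-methylcyclopent-2-en-1-ol | CC1=CC(O)(CC1)C(C)([Se]C)c1oc(OC)c(C)c(=O)c1C
F3 | step 4 | racemic 2-(6-methoxy-3,5-dimethyl-4-oxo-4H-pyran-2-yl)-2,4-dimethylcyclohex-3-en-1-one | CC1=CC(C)(c2oc(OC)c(C)c(=O)c2C)C(=O)CC1
F4 | step 9 | (6S)-6-(6-methoxy-3,5-dimethyl-4-oxo-4H-pyran-2-yl)-2,4,6-trimethylcyclohexa-1,4-dien-1-yl trifluoromethanesulfonate | CC1=C[C@@](C)(c2oc(OC)c(C)c(=O)c2C)C(OS(=O)(=O)C(F)(F)F)=C(C)C1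
F5 | step 9 | 1-[(6R)-6-(6-methoxy-3,5-dimethyl-4-oxo-4H-pyran-2-yl)-2,4,6-trimethylcyclohexa-1,4-dien-1-yl]ethan-1-one | CC1=C[C@@](C)(c2oc(OC)c(C)c(=O)c2C)C(C(C)=O)=C(C)C1
F6 | step 9 | 1-[(1S,6R)-6-(6-methoxy-3,5-dimethyl-4-oxo-4H-pyran-2-yl)-2,4,6-trimethylcyclohexa-2,4-dien-1-yl]ethan-1-one | CC(=O)[C@H]1C(C)=CC(C)=C[C@@]1(C)c1oc(OC)c(C)c(=O)c1C
F7 | step 9 | 1-[(1S,6R)-6-(6-methoxy-3,5-dimethyl-4-oxo-4H-pyran-2-yl)-2,4,6-trimethylcyclohexa-2,4-dien-1-yl]ethenyl trifluoromethanesulfonate | C=C(OS(=O)(=O)C(F)(F)F)[C@H]1C(C)=CC(C)=C[C@@]1(C)c1oc(OC)c(C)c(=O)c1C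
F8 | step 11 | triethyl({2-[(1S,2R,3R,6R)-3-(6-methoxy-3,5-dimethyl-4-oxo-4H-pyran-2-yl)-1,3,5-trimethyl-7-oxabicyclo[4.1.0]hept-4-en-2-yl]prop-2-en-1-yl}oxy)silane | C=C(CO[Si](CC)(CC)CC)[C@H]1[C@]2(C)O[C@@H]2C(C)=C[C@@]1(C)c1oc(OC)c(C)c(=O)c1C
F9 | step 11 | 2-[(1S,2R,3R,6R)-3-(6-methoxy-3,5-dimethyl-4-oxo-4H-pyran-2-yl)-1,3,5-trimethyl-7-oxabicyclo[4.1.0]hept-4-en-2-yl]prop-2-en-1-ol | C=C(CO)[C@H]1[C@]2(C)O[C@@H]2C(C)=C[C@@]1(C)c1oc(OC)c(C)c(=O)c1C
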